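We want to know what share of single product in single product plus bis adduct each manner of addition leaves at the end, and in which flask that share stands highest.

in all of them: time 3.0 h

| flask | substrate | partner | temperature | remark |
|---|---|---|---|---|
| west | 0.050 M | 0.0450 M (fed, over 15 min) | 5 °C | all else is in the flask from the start; the feed brings no volume worth counting |
| south | 0.050 M | 0.0450 M (fed, over 2.5 h) | 5 °C | all else is in the flask from the start; the feed brings no volume worth counting |
| south-east | 0.050 M (fed, over 2.5 h) | 0.0450 M | 5 °C | all else is in the flask from the start; the feed brings no volume worth counting |
| east | 0.050 M (fed, over 2.5 h) | 0.0450 M |  | the addition at −15 °C, then warmed to 5 °C; the feed brings no volume worth counting |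

    partner + single product → bis adduct (k1 = 0.0526 M⁻¹ s⁻¹, Ea1 = 65.0 kJ mol⁻¹)
    substrate + partner → single product (k2 = 0.0181 M⁻¹ s⁻¹, Ea2 = 57.0 kJ mol⁻¹)
    substrate + partner → other mono adduct (k3 = 0.0127 M⁻¹ s⁻¹, Ea3 = 66.0 kJ mol⁻¹)
    partner ⇌ dormant form (K4 = 15, k4 = 0.00683 s⁻¹, Ea4 = 70.0 kJ mol⁻¹, ΔH4 = 52.0 kJ mol⁻¹)
    partner → decomposed reagent (k5 = 4.98 × 10⁻⁴ s⁻¹, Ea5 = 79.0 kJ mol⁻¹)
    partner + other mono adduct → bis adduct (k6 = 0.00656 M⁻¹ s⁻¹, Ea6 = 64.0 kJ mol⁻¹)
    (constants at 5 °C)

* the best flask by share of single product in single product plus bis adduct; "all alike" if 1.5 percentage points covers them all (west / south / south-east / east / all alike)
* share of single product in single product plus bis adduct at the end, west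
* share of single product in single product plus bis adduct at the end, south
* share of single product in single product plus bis adduct at the end, south-east
* share of single product in single product plus bis adduct at the end, east

- all constants are for 5 °C and move with temperature by the activation energies and enthalpies

We begin at the short end of the ladder of times. Partner and dormant form exchange, by that step alone, with a relaxation half-life of 1.59 min, shorter than the quick feed of 15 min in west. So we take the two as one pool, with free partner about one part in 16.0 of it at equilibrium. On the next rung, that pool would last 2.89 h against substrate at its charge and 8.92 h against decomposition, so substrate takes partner faster. Together they give a pool life of 2.18 h, shorter than the 3.0 h run.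

The end state comes from a budget. The steps that build the products each carry free partner as a factor, so in west and south, each at one temperature with its substrate in from the start, free partner cancels from their ratios. The products there then follow from y, the fraction of substrate left, and the feed schedule enters through y. The carried quantity is the overrun ratio, the constant of partner on single product divided by the sum of the constants of partner on substrate, 1.71; the usual term is selectivity factor. Single product, as a fraction of the charge, is then m(y − y^s)/(s − 1), where s is that ratio and m = 0.588 is the part of first attack that gives single product. Other mono adduct follows the same form with the other part of first attack and its own ratio, 0.213, and bis adduct is the reacted rest.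

Holding substrate at its charge and leaving out what the mono adducts take, the whole pool used up gives minus ln y = 0.680, which would leave 50.7 % of the substrate. Counting partner as delivered at the midpoint of its feed, west has covered 73.3 % of that reach by the end. That leaves 60.8 % of its substrate and gives a share of 62.6 %. South leaves 68.7 % and gives 70.3 %. In south-east and east the substrate is not in from the start, so our reckoning stops there and we commit to no number for them.

The forecast gives 66 % for west, 69 % for south, 71 % for south-east and 72 % for east and names east, above our figure for west and below our figure for south, holding that the share depends mainly on “how little single product has met free partner”.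

The flasks end at 62.7 % in west, 69.5 % in south, 72.4 % in south-east and 75.3 % in east, so east stands highest. West holds 60.9 % of its substrate at 3.00 h against our 60.8 %, and south holds 67.8 % against our 68.7 %. The neighbour of west with 0.11 M of partner takes the same reckoning: its reach comes to 1.66, and we reckon 29.6 % of the substrate left. With the overrun ratio still 1.71, the share comes to 31.2 %. That neighbour holds 27.7 % of its substrate and ends at 29.3 %.

The constants belong to no real substance.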